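**The ratio.** The ratio of two slopes, north-east over south at twice the charge, tells you what this flask holds at 1.5 h. L is fed in portions and turns into D, with Q and G present from the start.

| setting | north-east | south | flask |
|---|---|---|---|
| L | 0.020 M (in portions, 4) | 0.010 M (in portions, 4) | 0.020 M (in portions, 4) |
| Q | 1.2 equiv | 1.2 equiv | 1.20 equiv |
| G | 1.8 equiv | 1.8 equiv | 1.80 equiv |
| remark | the very flask that is asked about, followed so far; portions every 2.0 min | run made earlier; portions every 2.0 min | the portions of L follow each other after 2.0 min, the first at the start |
| time |  |  | 1.5 h |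

| run | time / min | L / % | D / % |
|---|---|---|---|
| north-east | 2.00 | 25.3 | 0 |
| north-east | 6.00 | 73.7 | 5.0 |
| north-east | 10.0 | 95.6 | 4.5 |
| north-east | 15.0 | 91.9 | 7.5 |
| north-east | 20.0 | 90.3 | 9.9 |
| north-east | 30.0 | 82.6 | 18.2 |
| north-east | 40.0 | 78.4 | 23.6 |
| south | 5.00 | 75.5 | 0.4 |
| south | 10.0 | 96.2 | 2.7 |
| south | 15.0 | 94.4 | 5.0 |
| south | 20.0 | 91.7 | 7.4 |
| south | 25.0 | 89.1 | 10.3 |
| south | 30.0 | 87.1 | 12.1 |
| south | 40.0 | 84.0 | 14.7 |

(scatter of a reading: 1 percentage point)

- the state of affairs at 1.5 h: stopped, and by what, or still going (all of L has reacted / forward and back rates have come level / it is still moving / Q has run out first)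
- conversion of L at 1.5 h
- amount of D at 1.5 h, in percent of the L charged

- the numbers in the tables scatter with a standard deviation of 1 percentage point
- the reaction counts as stopped when no species that holds the L changes by six tenths of a point or more over the second half of the time

**Mean slopes.** Replace each curve from 10.0 min to 40.0 min by its mean: D gained, per minute, per mean fraction of L. North-east reads 0.00732 min⁻¹ and south 0.00444 min⁻¹, a ratio of 1.65. The charge exponent n, the power of the charge in that fractional rate, reads 0.721, making the apparent order 1.72.

**The puzzle.** Yet north-east's D slope, as read, rises while L falls: 0.00540 min⁻¹ up to 20.0 min, then 0.00685 min⁻¹. That order asks for a fall of 8.31 × 10⁻⁴ min⁻¹, but the scatter on the first slope is 0.00141 min⁻¹, which is larger. You can't see that fall in these readings.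

**My reckoning.** Count time from the mean feeding time, 3.00 min. With a rate constant of 0.00809 min⁻¹ at full charge, L keeps 56.6% at 1.5 h. That gives 43.4% conversion, all of it taken as D, and a loss of 17 percentage points over the second half, so by this reckoning the flask is still moving.

**The result.** The forecast says it is still moving, with 42% conversion and 42% D, noting “Q is far from exhausted”. The computed flask reads: it is still moving, with 40.8% conversion and 40.8% D; that conversion is 2.6 points below my figure.

    L + J → X + D (k = 6.90 M⁻¹ min⁻¹)
    J + X ⇌ G, settled at all times (K = 76000 M⁻¹)
    X + Q ⇌ Z (K = 6.10 × 10⁵ M⁻¹, k = 28.0 M⁻¹ min⁻¹)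

**What stands.** At 0.573 h in this flask, the forward step X + Q to Z taken alone gives X a half-life of 1.6 min and Q one of 0.92 h; at 1.50 h this flask holds X at 2.58% of the L charge and Z at 82.4%. For the neighbour with 0.0050 M of L, half the south charge, n scales south's constant to 0.00290 min⁻¹, giving 20.7% conversion; computed, it reaches 24.2%.

The numbers in the tables were generated by integration from invented constants; the scatter is artificial.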